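The synthesis rests on cutting the biaryl bond between C1 of the benzene ring and C2 of the pyrrole ring. The key step exploits the phenol oxygen on the benzene carbon adjacent to C1: this ring can be redrawn as a cyclohexadienone whose α-carbon bears a diazo group, an o-quinone diazide. Rhodium(II) turns it into a quinoid carbene that is attacked by the nitrogen-adjacent α-carbon of unprotected pyrrole. Loss of N2 and rearomatisation of both rings deliver the free 2-(2-hydroxyaryl)pyrrole in one operation, with both aryl C–Br bonds untouched and no protecting group. The precursor is thus a non-aromatic dibromodiazodienone. Threefold bromination of the pyrrole ring completes the target.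

Key step: step 2

Remark: the target has no stereocentre, and its aryl–pyrrole axis (flanked only by OH/H and by NH/Br on a five-membered ring) should rotate freely at room temperature, so the compound is achiral and no enantiocontrol is needed.

Step 1
Reactants: 1 2-amino-4,6-dibromophenol
Product: 3 2,4-dibromo-6-diazocyclohexa-2,4-dien-1-one, via diazonium chloride 2 (not isolated)
Conditions: NaNO2 (1.0 equiv), 2 M aq HCl, MeCN, 0 °C; then NaHCO3 to pH 7; CH2Cl2 extraction, dark, ≤ 25 °C (energetic, light-sensitive diazo compound: never heated neat)
Reagents that add atoms: sodium nitrite, [Na+].[O-]N=O; hydrochloric acid, Cl (supplies only the chloride counter-ion of intermediate 2)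
Why: Diazotisation: nitrous acid converts the primary arylamine into the o-hydroxy diazonium salt 2, whose OH is acidified so strongly by the ortho N2+ group and the two bromines that bicarbonate removes the proton and leaves the neutral, extractable o-quinone diazide 3; both bromines stand meta to N2+ and so are not activated for displacement by chloride or water.

Step 2
Reactants: 3 2,4-dibromo-6-diazocyclohexa-2,4-dien-1-one; 4 1H-pyrrole
Product: 6 2,4-dibromo-6-(1H-pyrrol-2-yl)phenol, via pyrrolium phenolate 5 (not isolated)
Conditions: Rh2(esp)2 (1 mol %), 4 (5 equiv), ClCH2CH2Cl, 70 °C, slow addition of 3, Ar, dark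
Reagents that add atoms: none
Why: Rh2(esp)2 expels N2 from the diazo carbon C6 of 3 and gives an electrophilic rhodium quinoid carbene, which the α-carbon C2 of pyrrole attacks; release of rhodium leaves the 2H-pyrrolium phenolate 5, and shift of its C2 proton to the phenolate oxygen rearomatises both rings to 6. The closest known reaction type is the metal-carbene C–H arylation of electron-rich arenes and heteroarenes with quinone diazides, together with the C2-selective substitution of N–H pyrrole by rhodium carbenoids of α-diazocarbonyl compounds. No ring is closed and no lasting stereocentre is formed, since the sp3 carbon of 5 is flattened again in the proton shift. The site on the benzene ring is fixed by the position of the diazo group, and C2 of pyrrole is preferred over C3 and over N–H insertion because its σ-complex is the best stabilised and the nitrogen lone pair is tied up in the aromatic sextet. Rh(II) does not insert into the two C–Br bonds, which a Pd(0) coupling would endanger, and a metal-bound carbene generated thermally in the dark should avoid the Wolff ring contraction typical of photolysed o-quinone diazides. Excess pyrrole and slow addition of 3 should hold back O–H insertion into the product phenol and a second arylation, and a formal [3+2] adduct (phenolate oxygen closing on pyrrole C3) would reopen to 6 by aromatisation.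

Step 3
Reactants: 6 2,4-dibromo-6-(1H-pyrrol-2-yl)phenol
Product: 9 pentabromopseudilin [2,3,4-tribromo-5-(3,5-dibromo-2-hydroxyphenyl)-1H-pyrrole], via monobromopyrrole 7 (not isolated), via dibromopyrrole 8 (not isolated)
Conditions: NBS (3.0 equiv), THF, −78 °C → rt, dark
Reagents that add atoms: N-bromosuccinimide, O=C1CCC(=O)N1Br
Why: Electrophilic aromatic bromination: the π-excessive pyrrole ring of 6 is far more nucleophilic than the phenol ring, whose positions ortho and para to OH are all occupied (Br, Br, pyrrolyl), so three equivalents of NBS should fill C5 first (7) and then the two β-positions (8, then 9; their order is immaterial) without touching the benzene ring.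

Compound list
1 | 2-amino-4,6-dibromophenol (OH at C1, NH2 at C2, Br at C4 and C6) | Nc1cc(Br)cc(Br)c1O | starting material
2 | 3,5-dibromo-2-hydroxybenzenediazonium chloride | Oc1c(Br)cc(Br)cc1[N+]#N.[Cl-] | intermediate
3 | 2,4-dibromo-6-diazocyclohexa-2,4-dien-1-one (o-quinone diazide: C1 ketone, Br at C2 and C4, diazo group at C6) | O=C1C(Br)=CC(Br)=CC1=[N+]=[N-] | intermediate
4 | 1H-pyrrole | c1cc[nH]c1 | starting material
5 | 2,4-dibromo-6-(2H-pyrrol-1-ium-2-yl)phenolate (zwitterionic σ-adduct; its sp3 carbon is transient and racemic) | [O-]c1c(Br)cc(Br)cc1C1C=CC=[NH+]1 | intermediate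
6 | 2,4-dibromo-6-(1H-pyrrol-2-yl)phenol | Oc1c(Br)cc(Br)cc1-c1ccc[nH]1 | intermediate
7 | 2,4-dibromo-6-(5-bromo-1H-pyrrol-2-yl)phenol | Oc1c(Br)cc(Br)cc1-c1ccc(Br)[nH]1 | intermediate
8 | 2,4-dibromo-6-(4,5-dibromo-1H-pyrrol-2-yl)phenol | Oc1c(Br)cc(Br)cc1-c1cc(Br)c(Br)[nH]1 | intermediate
9 | pentabromopseudilin, 2,3,4-tribromo-5-(3,5-dibromo-2-hydroxyphenyl)-1H-pyrrole (achiral) | Oc1c(Br)cc(Br)cc1-c1[nH]c(Br)c(Br)c1Br | target

Total step count: 3. Longest linear sequence: 3 steps (1 → 3 → 6 → 9).

Steps most likely to fail

Step 2 (key step). Several things may go wrong: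
- carbene transfer to the wrong site (N–H or O–H insertion, or attack at pyrrole C3)
- Wolff ring contraction of the diazodienone
- azo coupling of undecomposed diazide with pyrrole
- inhibition of the catalyst by the chelating product

The fallback replaces carbene transfer by cross-coupling and sets out from 3. Iodo-dediazoniation with KI in aq HCl (0 °C → rt) should give 2,4-dibromo-6-iodophenol F1. A C–I-selective Suzuki–Miyaura coupling with commercial N-Boc-pyrrol-2-ylboronic acid (XPhos Pd G3, K3PO4, THF/H2O, rt) should give tert-butyl 2-(3,5-dibromo-2-hydroxyphenyl)-1H-pyrrole-1-carboxylate F2. Methanolysis of the Boc group (K2CO3, MeOH) brings the material back to the route at 6.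

Step 1. Three things may go wrong:
- oxidation of the electron-rich aminophenol by nitrous acid
- self-coupling of the diazonium ion with unreacted aminophenol
- decomposition of the diazide by light or heat during isolation

The fallback gives up diazo chemistry, moves all five brominations to the end, and sets out from 4. Iridium-catalysed C–H borylation of excess 4 (B2pin2, [Ir(OMe)(cod)]2, dtbpy, hexane) should give 2-(4,4,5,5-tetramethyl-1,3,2-dioxaborolan-2-yl)-1H-pyrrole F3. Suzuki–Miyaura coupling with commercial 2-iodophenol (Pd(dppf)Cl2, K3PO4, dioxane/H2O, 60 °C) should give 2-(1H-pyrrol-2-yl)phenol F4. Fivefold bromination (NBS, 5 equiv, MeCN, −20 °C → rt) should fill the three pyrrole carbons. It should then fill the free ortho and para positions of the phenol, to which the OH group directs, and so rejoins the route at 9.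

Step 3. Three things may go wrong:
- oxidation of the pyrrolylphenol to quinoid or polymeric material
- ipso attack on the phenol ring with dearomatisation
- incomplete bromination at the hindered pyrrole carbon next to the aryl group

The fallback masks the phenol and sets out from 6. O-Methylation (MeI, K2CO3, acetone), selective because the phenol is far more acidic than the pyrrole N–H, should give 2-(3,5-dibromo-2-methoxyphenyl)-1H-pyrrole F5. Bromination (NBS, 3 equiv, THF, −78 °C → rt) should give 2,3,4-tribromo-5-(3,5-dibromo-2-methoxyphenyl)-1H-pyrrole F6. Ether cleavage (BBr3, CH2Cl2, −78 °C → rt, then water) returns to the route at 9.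

Further compounds
F1 | step 2 | 2,4-dibromo-6-iodophenol | Oc1c(Br)cc(Br)cc1I
F2 | step 2 | tert-butyl 2-(3,5-dibromo-2-hydroxyphenyl)-1H-pyrrole-1-carboxylate | CC(C)(C)OC(=O)n1cccc1-c1cc(Br)cc(Br)c1O
F3 | step 1 | 2-(4,4,5,5-tetramethyl-1,3,2-dioxaborolan-2-yl)-1H-pyrrole | CC1(C)OB(OC1(C)C)c1ccc[nH]1
F4 | step 1 | 2-(1H-pyrrol-2-yl)phenol | Oc1ccccc1-c1ccc[nH]1
F5 | step 3 | 2-(3,5-dibromo-2-methoxyphenyl)-1H-pyrrole | COc1c(Br)cc(Br)cc1-c1ccc[nH]1
F6 | step 3 | 2,3,4-tribromo-5-(3,5-dibromo-2-methoxyphenyl)-1H-pyrrole | COc1c(Br)cc(Br)cc1-c1[nH]c(Br)c(Br)c1Br
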